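**Strategy.** The ester C–O bond to the tertiary alcohol is never made directly. The cyclohexene ring of the p-menth-1-ene unit is cut at C3–C4 and C5–C6, because its oxygen-bearing quaternary C4 sits para to the methyl-bearing C1 of the C1=C2 double bond, the pattern of an isoprene [4+2] adduct. One catalytic asymmetric Diels–Alder reaction therefore builds the carbocycle, the para regiochemistry and the only stereocentre (C4, R). Its dienophile is a 2-aroyloxyacrolein that already carries the silyl-protected 3,5-diprenyl-4-hydroxybenzoyl group on the enol oxygen. The formyl group of the adduct, two carbons short of isopropyl, is elaborated afterwards.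

Key step: step 7

Assumption: the sense of induction of the binaphthyl diammonium catalyst with this aroyloxyacrolein and isoprene is not taken as settled; the steps are written with the (R)-diamine, and the (S)-diamine (also commercial) would be used instead if the adduct proved to be the S enantiomer.

**Step 1**
Reactants: 1 methyl 4-hydroxybenzoate; 2 prenyl bromide (1-bromo-3-methylbut-2-ene)
Product: 4 methyl 4-hydroxy-3,5-bis(3-methylbut-2-en-1-yl)benzoate, via monoprenylated ester 3 (not isolated)
Conditions: NaH (2.2 equiv, two portions), 2 (2.3 equiv, two portions), PhMe, 0 °C → rt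
Reagents that add atoms: prenyl bromide (second equivalent), CC(C)=CCBr
Why: Ortho C-allylation of a sodium phenoxide held as a tight ion pair in a non-polar solvent should occur twice in the flask, the para position being blocked by the ester; the first equivalent of 2 gives 3, and after re-deprotonation of 3 the second equivalent of 2 alkylates the remaining ortho position.

**Step 2**
Reactants: 4 methyl 4-hydroxy-3,5-bis(3-methylbut-2-en-1-yl)benzoate
Product: 5 4-hydroxy-3,5-bis(3-methylbut-2-en-1-yl)benzoic acid
Conditions: KOH, MeOH/H2O, 65 °C; then 1 M HCl to pH 3, 0 °C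
Reagents that add atoms: potassium hydroxide, [K+].[OH-]
Why: Saponification of the methyl ester should be clean because phenoxide, prenyl olefins and arene tolerate hot aqueous alkali, and the brief cold acidification avoids acid-induced chroman formation.

**Step 3**
Reactants: 5 4-hydroxy-3,5-bis(3-methylbut-2-en-1-yl)benzoic acid
Product: 7 3,5-bis(3-methylbut-2-en-1-yl)-4-(triisopropylsilyloxy)benzoic acid, via bis-silylated silyl ester 6 (not isolated)
Conditions: iPr3SiOTf (2.3 equiv), 2,6-lutidine, CH2Cl2, 0 °C → rt, aqueous wash; crude 6, K2CO3, MeOH/THF/H2O, rt; then 1 M HCl to pH 3, 0 °C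
Reagents that add atoms: triisopropylsilyl trifluoromethanesulfonate, CC(C)[Si](OS(=O)(=O)C(F)(F)F)(C(C)C)C(C)C
Why: Silyl triflate silylation should cap both acidic OH groups, including the ortho,ortho-disubstituted phenol, and mild carbonate hydrolysis should then remove only the far more labile silyl ester.

**Step 4**
Reactants: 7 3,5-bis(3-methylbut-2-en-1-yl)-4-(triisopropylsilyloxy)benzoic acid
Product: 8 3,5-bis(3-methylbut-2-en-1-yl)-4-(triisopropylsilyloxy)benzoyl chloride
Conditions: 1-chloro-N,N,2-trimethylprop-1-en-1-amine, CH2Cl2, 0 °C → rt; used crude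
Reagents that add atoms: 1-chloro-N,N,2-trimethylprop-1-en-1-amine, CC(C)=C(Cl)N(C)C
Why: Acid chloride formation with an α-chloroenamine runs under neutral conditions, so no HCl is released that could add to the prenyl olefins or open the silyl ether.

**Step 5**
Reactants: 8 3,5-bis(3-methylbut-2-en-1-yl)-4-(triisopropylsilyloxy)benzoyl chloride; 9 2,2-dimethyl-1,3-dioxan-5-one
Product: 11 2,2-dimethyl-4H-1,3-dioxin-5-yl 3,5-bis(3-methylbut-2-en-1-yl)-4-(triisopropylsilyloxy)benzoate, via potassium dioxinolate 10 (not isolated)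
Conditions: 9 (1.1 equiv), KN(SiMe3)2 (1.05 equiv), THF, −78 °C; then 8, −78 → −20 °C
Reagents that add atoms: none
Why: O-acylation of a potassium ketone enolate by a hard aroyl chloride (enol ester formation) should dominate for this oxygen-rich enolate, placing the aroyl group on the enol oxygen.

**Step 6**
Reactants: 11 2,2-dimethyl-4H-1,3-dioxin-5-yl 3,5-bis(3-methylbut-2-en-1-yl)-4-(triisopropylsilyloxy)benzoate
Product: 12 3-oxoprop-1-en-2-yl 3,5-bis(3-methylbut-2-en-1-yl)-4-(triisopropylsilyloxy)benzoate
Conditions: PhMe (dilute), 110 °C, N2 sweep; used at once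
Reagents that add atoms: none
Why: Thermal retro-hetero-Diels–Alder reaction of the 4H-1,3-dioxin, driven by loss of volatile acetone, should unmask the 2-acyloxyacrolein without touching any other group.

**Step 7**
Reactants: 12 3-oxoprop-1-en-2-yl 3,5-bis(3-methylbut-2-en-1-yl)-4-(triisopropylsilyloxy)benzoate; 13 isoprene
Product: 14 (R)-1-formyl-4-methylcyclohex-3-en-1-yl 3,5-bis(3-methylbut-2-en-1-yl)-4-(triisopropylsilyloxy)benzoate
Conditions: (R)-1,1′-binaphthyl-2,2′-diamine (10 mol %), (CF3SO2)2NH (19 mol %), 13 (5 equiv), EtCN, −75 → −40 °C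
Reagents that add atoms: none
Why: The primary amine of the diammonium salt should condense with the aldehyde of 12 to an iminium ion whose LUMO is lowered and polarised towards the terminal CH2, and isoprene should add to it in a concerted asynchronous [4+2] cycloaddition before hydrolysis releases 14 and the catalyst. The closest known reaction type is the enantioselective Diels–Alder reaction of 2-acyloxyacroleins with cyclic and acyclic dienes under chiral primary ammonium salt catalysis. The six-membered carbocycle closes intermolecularly in this single suprafacial cycloaddition, which forms C3–C4 and C5–C6. C4, the only new stereocentre, is controlled by the binaphthyl axis of the catalyst, which shields one face of the iminium ion while the second N–H hydrogen-bonds the aroyl carbonyl and fixes the iminium geometry. The step needs facial selectivity, para regioselectivity and chemoselectivity: the first rests on the catalyst, the second on the large HOMO coefficient at the isoprene terminus next to the methyl-bearing carbon meeting the dienophile CH2, and the third on the prenyl olefins being unactivated trisubstituted alkenes and on the low temperature, which suppresses the uncatalysed pathway.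

**Step 8**
Reactants: 14 (R)-1-formyl-4-methylcyclohex-3-en-1-yl 3,5-bis(3-methylbut-2-en-1-yl)-4-(triisopropylsilyloxy)benzoate
Product: 15 (1R)-1-(1-hydroxyethyl)-4-methylcyclohex-3-en-1-yl 3,5-bis(3-methylbut-2-en-1-yl)-4-(triisopropylsilyloxy)benzoate (both carbinol epimers)
Conditions: MeTi(OiPr)3 (1.5 equiv), THF, −40 → −10 °C; cold aq. NH4Cl
Reagents that add atoms: methyltitanium triisopropoxide, C[Ti](OC(C)C)(OC(C)C)OC(C)C
Why: Chemoselective carbonyl addition of the weakly basic organotitanium reagent should occur at the activated aldehyde and not at the aryl ester, the carbinol centre forming as an epimer mixture that the next step erases, while the low temperature and the poorly nucleophilic titanium alkoxide disfavour 1,2-acyl migration.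

**Step 9**
Reactants: 15 (1R)-1-(1-hydroxyethyl)-4-methylcyclohex-3-en-1-yl 3,5-bis(3-methylbut-2-en-1-yl)-4-(triisopropylsilyloxy)benzoate
Product: 16 (R)-1-acetyl-4-methylcyclohex-3-en-1-yl 3,5-bis(3-methylbut-2-en-1-yl)-4-(triisopropylsilyloxy)benzoate
Conditions: Dess–Martin periodinane, CH2Cl2, 0 °C → rt
Reagents that add atoms: none
Why: Dess–Martin oxidation should convert the secondary alcohol into the methyl ketone under near-neutral conditions that spare olefins, ester and silyl ether, and C4 carries no hydrogen that could epimerise.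

**Step 10**
Reactants: 16 (R)-1-acetyl-4-methylcyclohex-3-en-1-yl 3,5-bis(3-methylbut-2-en-1-yl)-4-(triisopropylsilyloxy)benzoate
Product: 17 (R)-4-methyl-1-(prop-1-en-2-yl)cyclohex-3-en-1-yl 3,5-bis(3-methylbut-2-en-1-yl)-4-(triisopropylsilyloxy)benzoate
Conditions: Zn, CH2Br2, TiCl4, THF, −40 → 5 °C (reagent pre-formed); then 16, CH2Cl2, 0 °C → rt
Reagents that add atoms: dibromomethane, BrCBr
Why: Takai–Lombardo methylenation uses a non-basic zinc–titanium methylene reagent that converts ketones but not esters, so it should avoid enolisation of the α-aroyloxy ketone and the base-induced acyl transfer that a phosphorus ylide could provoke.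

**Step 11**
Reactants: 17 (R)-4-methyl-1-(prop-1-en-2-yl)cyclohex-3-en-1-yl 3,5-bis(3-methylbut-2-en-1-yl)-4-(triisopropylsilyloxy)benzoate
Product: 18 (R)-4-methyl-1-(propan-2-yl)cyclohex-3-en-1-yl 3,5-bis(3-methylbut-2-en-1-yl)-4-(triisopropylsilyloxy)benzoate
Conditions: H2 (1 atm), RhCl(PPh3)3 (10 mol %), PhH/EtOH, rt
Reagents that add atoms: none
Why: Homogeneous hydrogenation with RhCl(PPh3)3 should reduce the 1,1-disubstituted alkene much faster than the three trisubstituted alkenes and does not hydrogenolyse the allylic ester.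

**Step 12**
Reactants: 18 (R)-4-methyl-1-(propan-2-yl)cyclohex-3-en-1-yl 3,5-bis(3-methylbut-2-en-1-yl)-4-(triisopropylsilyloxy)benzoate
Product: 19 (R)-4-methyl-1-(propan-2-yl)cyclohex-3-en-1-yl 4-hydroxy-3,5-bis(3-methylbut-2-en-1-yl)benzoate
Conditions: Bu4NF (1.2 equiv), AcOH (1.2 equiv), THF, 0 °C
Reagents that add atoms: none
Why: Fluoride-induced desilylation of the aryl silyl ether, buffered with acetic acid so that the phenoxide is protonated at once, should leave the hindered tertiary ester and all olefins intact.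

**Compound list**
1 | methyl 4-hydroxybenzoate | COC(=O)c1ccc(O)cc1 | starting material
2 | prenyl bromide (1-bromo-3-methylbut-2-ene) | CC(C)=CCBr | starting material
3 | methyl 4-hydroxy-3-(3-methylbut-2-en-1-yl)benzoate | COC(=O)c1ccc(O)c(CC=C(C)C)c1 | intermediate
4 | methyl 4-hydroxy-3,5-bis(3-methylbut-2-en-1-yl)benzoate | COC(=O)c1cc(CC=C(C)C)c(O)c(CC=C(C)C)c1 | intermediate
5 | 4-hydroxy-3,5-bis(3-methylbut-2-en-1-yl)benzoic acid | CC(C)=CCc1cc(C(=O)O)cc(CC=C(C)C)c1O | intermediate
6 | triisopropylsilyl 3,5-bis(3-methylbut-2-en-1-yl)-4-(triisopropylsilyloxy)benzoate | CC(C)=CCc1cc(C(=O)O[Si](C(C)C)(C(C)C)C(C)C)cc(CC=C(C)C)c1O[Si](C(C)C)(C(C)C)C(C)C | intermediate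
7 | 3,5-bis(3-methylbut-2-en-1-yl)-4-(triisopropylsilyloxy)benzoic acid | CC(C)=CCc1cc(C(=O)O)cc(CC=C(C)C)c1O[Si](C(C)C)(C(C)C)C(C)C | intermediate
8 | 3,5-bis(3-methylbut-2-en-1-yl)-4-(triisopropylsilyloxy)benzoyl chloride | CC(C)=CCc1cc(C(=O)Cl)cc(CC=C(C)C)c1O[Si](C(C)C)(C(C)C)C(C)C | intermediate
9 | 2,2-dimethyl-1,3-dioxan-5-one | CC1(C)OCC(=O)CO1 | starting material
10 | potassium 2,2-dimethyl-4H-1,3-dioxin-5-olate | CC1(C)OCC([O-])=CO1.[K+] | intermediate
11 | 2,2-dimethyl-4H-1,3-dioxin-5-yl 3,5-bis(3-methylbut-2-en-1-yl)-4-(triisopropylsilyloxy)benzoate | CC(C)=CCc1cc(C(=O)OC2=COC(C)(C)OC2)cc(CC=C(C)C)c1O[Si](C(C)C)(C(C)C)C(C)C | intermediate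
12 | 3-oxoprop-1-en-2-yl 3,5-bis(3-methylbut-2-en-1-yl)-4-(triisopropylsilyloxy)benzoate | CC(C)=CCc1cc(C(=O)OC(=C)C=O)cc(CC=C(C)C)c1O[Si](C(C)C)(C(C)C)C(C)C | intermediate
13 | isoprene | C=CC(C)=C | starting material
14 | (R)-1-formyl-4-methylcyclohex-3-en-1-yl 3,5-bis(3-methylbut-2-en-1-yl)-4-(triisopropylsilyloxy)benzoate | CC(C)=CCc1cc(C(=O)O[C@@]2(C=O)CC=C(C)CC2)cc(CC=C(C)C)c1O[Si](C(C)C)(C(C)C)C(C)C | intermediate
15 | (1R)-1-(1-hydroxyethyl)-4-methylcyclohex-3-en-1-yl 3,5-bis(3-methylbut-2-en-1-yl)-4-(triisopropylsilyloxy)benzoate, both carbinol epimers | CC(C)=CCc1cc(C(=O)O[C@@]2(C(C)O)CC=C(C)CC2)cc(CC=C(C)C)c1O[Si](C(C)C)(C(C)C)C(C)C | intermediate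
16 | (R)-1-acetyl-4-methylcyclohex-3-en-1-yl 3,5-bis(3-methylbut-2-en-1-yl)-4-(triisopropylsilyloxy)benzoate | CC(C)=CCc1cc(C(=O)O[C@@]2(C(C)=O)CC=C(C)CC2)cc(CC=C(C)C)c1O[Si](C(C)C)(C(C)C)C(C)C | intermediate
17 | (R)-4-methyl-1-(prop-1-en-2-yl)cyclohex-3-en-1-yl 3,5-bis(3-methylbut-2-en-1-yl)-4-(triisopropylsilyloxy)benzoate | CC(C)=CCc1cc(C(=O)O[C@@]2(C(C)=C)CC=C(C)CC2)cc(CC=C(C)C)c1O[Si](C(C)C)(C(C)C)C(C)C | intermediate
18 | (R)-4-methyl-1-(propan-2-yl)cyclohex-3-en-1-yl 3,5-bis(3-methylbut-2-en-1-yl)-4-(triisopropylsilyloxy)benzoate | CC(C)=CCc1cc(C(=O)O[C@@]2(C(C)C)CC=C(C)CC2)cc(CC=C(C)C)c1O[Si](C(C)C)(C(C)C)C(C)C | intermediate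
19 | (R)-4-methyl-1-(propan-2-yl)cyclohex-3-en-1-yl 4-hydroxy-3,5-bis(3-methylbut-2-en-1-yl)benzoate | CC(C)=CCc1cc(C(=O)O[C@@]2(C(C)C)CC=C(C)CC2)cc(CC=C(C)C)c1O | target

**Totals.** Total step count: 12. Longest linear sequence: 12 steps (1 → 19); compound 9 and isoprene 13 enter as purchased materials.

**Steps most likely to fail**

Step 7. Facial discrimination may be insufficient, or catalyst turnover too slow, with an acyclic diene and this bulky, electron-rich aroyl group, so that the adduct would form with low enantiomeric purity or not at a useful rate. The fallback sets out from acid chloride 8 and comes back at 18, taking C4 from the chiral pool instead of from a cycloaddition. Commercial (R)-terpinen-4-ol F1, after a check of the enantiomeric purity of the batch, would be deprotonated with n-BuLi in THF at −78 °C to lithium (R)-terpinen-4-olate F2. This would be acylated with 8 (−78 °C → rt), a standard esterification of a tertiary lithium alkoxide with an aroyl chloride that does not touch the stereocentre. Step 12 then follows unchanged.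

Step 8. The aroyl group may migrate from the tertiary oxygen to the newly formed secondary alkoxide through a cyclic orthoester, or be exchanged by isopropoxide, which would destroy the ester linkage the route is built to preserve. The fallback sets out from aldehyde 14 and comes back at ketone 16, and never generates an alkoxide next to the ester. Pinnick oxidation (NaClO2, NaH2PO4, large excess of 2-methylbut-2-ene, t-BuOH/H2O) would give (R)-4-methyl-1-{[3,5-bis(3-methylbut-2-en-1-yl)-4-(triisopropylsilyloxy)benzoyl]oxy}cyclohex-3-ene-1-carboxylic acid F3. Treatment with 1-chloro-N,N,2-trimethylprop-1-en-1-amine in CH2Cl2 would give the corresponding acid chloride F4. One equivalent of Me2CuLi in Et2O at −78 °C would then convert the acid chloride into the methyl ketone 16 by acyl substitution.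

Step 11. Hydrogen uptake at the isopropenyl group, which is flanked by the quaternary carbon and the bulky aroyloxy group, may be so slow that forcing conditions begin to saturate the prenyl or ring olefins. The fallback sets out from 17 and comes back at 18, replacing catalytic hydrogenation by hydroboration and deoxygenation. 9-Borabicyclo[3.3.1]nonane in THF, which selects strongly for the 1,1-disubstituted alkene, would give the B-alkyl borane F5. Oxidation with NaBO3·4H2O would give the primary alcohol (1R)-1-(1-hydroxypropan-2-yl)-4-methylcyclohex-3-en-1-yl 3,5-bis(3-methylbut-2-en-1-yl)-4-(triisopropylsilyloxy)benzoate F6, as an inconsequential epimer mixture at the side-chain carbon. An Appel reaction (I2, PPh3, imidazole, CH2Cl2) would give the primary iodide F7. Hydride displacement with NaBH4 in DMSO would then deliver 18, the polar reduction being chosen over a tin hydride to exclude radical cyclisation onto the ring olefin.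

**Further compounds**
F1 | step 7 | (R)-terpinen-4-ol, (R)-4-methyl-1-(propan-2-yl)cyclohex-3-en-1-ol | O[C@@]1(C(C)C)CC=C(C)CC1
F2 | step 7 | lithium (R)-terpinen-4-olate | [Li+].[O-][C@@]1(C(C)C)CC=C(C)CC1
F3 | step 8 | (R)-4-methyl-1-{[3,5-bis(3-methylbut-2-en-1-yl)-4-(triisopropylsilyloxy)benzoyl]oxy}cyclohex-3-ene-1-carboxylic acid | CC(C)=CCc1cc(C(=O)O[C@@]2(C(=O)O)CC=C(C)CC2)cc(CC=C(C)C)c1O[Si](C(C)C)(C(C)C)C(C)C
F4 | step 8 | (R)-1-(chlorocarbonyl)-4-methylcyclohex-3-en-1-yl 3,5-bis(3-methylbut-2-en-1-yl)-4-(triisopropylsilyloxy)benzoate | CC(C)=CCc1cc(C(=O)O[C@@]2(C(=O)Cl)CC=C(C)CC2)cc(CC=C(C)C)c1O[Si](C(C)C)(C(C)C)C(C)C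
F5 | step 11 | (1R)-1-[1-(9-borabicyclo[3.3.1]nonan-9-yl)propan-2-yl]-4-methylcyclohex-3-en-1-yl 3,5-bis(3-methylbut-2-en-1-yl)-4-(triisopropylsilyloxy)benzoate | CC(C)=CCc1cc(C(=O)O[C@@]2(C(C)CB3C4CCCC3CCC4)CC=C(C)CC2)cc(CC=C(C)C)c1O[Si](C(C)C)(C(C)C)C(C)C
F6 | step 11 | (1R)-1-(1-hydroxypropan-2-yl)-4-methylcyclohex-3-en-1-yl 3,5-bis(3-methylbut-2-en-1-yl)-4-(triisopropylsilyloxy)benzoate | CC(C)=CCc1cc(C(=O)O[C@@]2(C(C)CO)CC=C(C)CC2)cc(CC=C(C)C)c1O[Si](C(C)C)(C(C)C)C(C)C
F7 | step 11 | (1R)-1-(1-iodopropan-2-yl)-4-methylcyclohex-3-en-1-yl 3,5-bis(3-methylbut-2-en-1-yl)-4-(triisopropylsilyloxy)benzoate | CC(C)=CCc1cc(C(=O)O[C@@]2(C(C)CI)CC=C(C)CC2)cc(CC=C(C)C)c1O[Si](C(C)C)(C(C)C)C(C)C
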